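## Retrosynthetic overview

1. The target comes from fluoride cleavage of all silyl groups in a silicon‑tethered pair of protected target molecules.
2. The C6–C7 and C6'–C7' bonds come from two Sonogashira couplings of a central C22 heptaene‑diyne (C10 trienedial plus two C6 enynyl phosphonium units), first with the ring B enol triflate, then with the ring A enol triflate.
3. Both ring triflates derive from (S)‑phorenol, made from ketoisophorone by asymmetric transfer hydrogenation; ring B follows by conjugate reduction and enolate triflation.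
4. Ring A: two phorenol units are joined through one diisopropylsilylene; the key step is a twofold anti epoxidation of this bis‑enone (two oxirane rings closed in one operation), followed by reductive opening to the trans‑3,4‑diol pattern.
5. Ring order: both cyclohexene rings are carried in ready‑made from ketoisophorone; the two oxiranes form together in step 3 and are opened in step 4.

Assumption: the E enynol and the all‑E C10 dialdehyde are bought as single isomers; all polyene steps are run under argon in dim light.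

## Route

Step 1
Reactants: 1 ketoisophorone (2,6,6‑trimethylcyclohex‑2‑ene‑1,4‑dione)
Product: 2 (S)‑phorenol, (4S)‑4‑hydroxy‑2,6,6‑trimethylcyclohex‑2‑en‑1‑one
Conditions: RuCl[(S,S)‑TsDPEN](p‑cymene) (0.5 mol%), HCO2H/Et3N 5:2, CH2Cl2, 25 °C
Reagents that add atoms: none
Why: Noyori asymmetric transfer hydrogenation reduces only the unhindered C4 carbonyl (the other is flanked by the quaternary carbon and the methyl‑bearing alkene carbon), and the (S,S) ligand, by analogy with aryl ketones, delivers hydride to the face that gives the S carbinol, which becomes C3 of ring A and C3' of ring B.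

Step 2
Reactants: 2 (S)‑phorenol (2 equiv)
Product: 4 diisopropylbis{[(1S)‑3,5,5‑trimethyl‑4‑oxocyclohex‑2‑en‑1‑yl]oxy}silane, via chlorosilyl ether 3 (not isolated)
Conditions: i‑Pr2SiCl2 (0.5 equiv), imidazole (2.5 equiv), DMF, 0 to 25 °C
Reagents that add atoms: dichlorodiisopropylsilane, CC(C)[Si](Cl)(Cl)C(C)C
Why: Stepwise silyl ether formation from a dichlorosilane touches no stereocentre, lets every later ring A operation run twofold on one substrate, and allows the meso diastereomer that arises from the minor enantiomer of 2 to be removed, raising optical purity.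

Step 3
Reactants: 4 silicon‑tethered bis‑enone
Product: 5 diisopropylbis{[(1R,5S,6R)‑1,3,3‑trimethyl‑2‑oxo‑7‑oxabicyclo[4.1.0]heptan‑5‑yl]oxy}silane
Conditions: t‑BuOOH (5.5 M in decane, 3 equiv), DBU (2.2 equiv), CH2Cl2, 0 °C
Reagents that add atoms: tert‑butyl hydroperoxide, CC(C)(C)OO
Why: Twofold Weitz–Scheffer nucleophilic epoxidation closes both oxirane rings in this one operation; tert‑butylperoxide adds to each β‑carbon anti to the neighbouring silyloxy group and the enolate closes on oxygen, so each epoxide is trans to the C3 oxygen and the future C4 configuration of ring A is fixed.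

Step 4
Reactants: 5 bis(epoxy ketone)
Product: 6 diisopropylbis{[(1S,2S)‑2‑hydroxy‑3,5,5‑trimethyl‑4‑oxocyclohexyl]oxy}silane (epimers at the methyl‑bearing α‑carbon)
Conditions: SmI2 (5 equiv), THF/MeOH 4:1, −90 °C
Reagents that add atoms: none
Why: Molander reductive opening of an α,β‑epoxy ketone cleaves only the α C–O bond via the ketyl, so the β C–O bond keeps its configuration and the trans relationship to the C3 oxygen; the α centre becomes CH as a mixture that is erased in step 6.

Step 5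
Reactants: 6 bis(β‑hydroxy ketone)
Product: 7 diisopropylbis{[(1S,2S)‑2‑[(tert‑butyldimethylsilyl)oxy]‑3,5,5‑trimethyl‑4‑oxocyclohexyl]oxy}silane
Conditions: TBSOTf (2.6 equiv), 2,6‑lutidine (4 equiv), CH2Cl2, −78 to 0 °C
Reagents that add atoms: tert‑butyldimethylsilyl trifluoromethanesulfonate, CC(C)(C)[Si](C)(C)OS(=O)(=O)C(F)(F)F
Why: Silyl ether formation with a silyl triflate and a hindered pyridine base protects the β‑hydroxyl without retro‑aldol cleavage and touches no stereocentre.

Step 6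
Reactants: 7 bis‑TBS ether
Product: 9 (diisopropylsilanediyl)bis(oxy) bis‑enol triflate, each ring a (3S,4S)‑3‑[(tert‑butyldimethylsilyl)oxy]‑2,6,6‑trimethylcyclohex‑1‑en‑1‑yl trifluoromethanesulfonate joined through O‑4, via dipotassium bis‑enolate 8 (not isolated)
Conditions: KN(SiMe3)2 (2.4 equiv), THF, −78 °C; then PhNTf2 (2.6 equiv), −78 to −30 °C
Reagents that add atoms: N‑phenylbis(trifluoromethanesulfonimide), O=S(=O)(N(c1ccccc1)S(=O)(=O)C(F)(F)F)C(F)(F)F
Why: Enolate O‑triflation can only go toward the methyl‑bearing α‑carbon because the other α‑carbon is quaternary, which converts the epimeric centre to sp2 and leaves C3 and C4 untouched, while the low temperature suppresses β‑elimination of silyloxide.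

Step 7
Reactants: 2 (S)‑phorenol
Product: 10 (4S)‑4‑[(tert‑butyldimethylsilyl)oxy]‑2,6,6‑trimethylcyclohex‑2‑en‑1‑one
Conditions: TBSCl (1.2 equiv), imidazole (2.5 equiv), DMF, 25 °C
Reagents that add atoms: tert‑butyldimethylsilyl chloride, CC(C)(C)[Si](C)(C)Cl
Why: Standard silyl ether formation of a secondary alcohol with no change at the stereocentre.

Step 8
Reactants: 10 TBS‑phorenol
Product: 12 (4R)‑4‑[(tert‑butyldimethylsilyl)oxy]‑2,6,6‑trimethylcyclohex‑1‑en‑1‑yl trifluoromethanesulfonate (ring B triflate), via lithium enolate 11 (not isolated)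
Conditions: LiBH(s‑Bu)3 (1.1 equiv), THF, −78 °C; then PhNTf2 (1.2 equiv), −78 to 0 °C
Reagents that add atoms: N‑phenylbis(trifluoromethanesulfonimide), O=S(=O)(N(c1ccccc1)S(=O)(=O)C(F)(F)F)C(F)(F)F
Why: Conjugate hydride addition of the bulky borohydride (1,2‑attack is blocked by the gem‑dimethyl and α‑methyl groups) gives a regiodefined enolate that is trapped on oxygen (Crisp–Scott enolate triflation); the carbinol centre is untouched and its descriptor changes from S to R only because the ring priorities change.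

Step 9
Reactants: 13 (E)‑3‑methylpent‑2‑en‑4‑yn‑1‑ol
Product: 14 [(2E)‑3‑methylpent‑2‑en‑4‑yn‑1‑yl]triphenylphosphonium bromide
Conditions: PPh3·HBr (1.05 equiv), MeOH, 25 °C
Reagents that add atoms: triphenylphosphine hydrobromide, [Br-].[PH+](c1ccccc1)(c1ccccc1)c1ccccc1
Why: Acid‑promoted substitution of the primary allylic alcohol by triphenylphosphine gives the allylic phosphonium salt (as in the industrial preparation of polyenyl Wittig salts) with the E alkene retained.

Step 10
Reactants: 14 enynyl phosphonium bromide (2.2 equiv), 15 (2E,4E,6E)‑2,7‑dimethylocta‑2,4,6‑trienedial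
Product: 18 (3E,5E,7E,9E,11E,13E,15E)‑3,7,12,16‑tetramethyloctadeca‑3,5,7,9,11,13,15‑heptaene‑1,17‑diyne, via ylide 16 (not isolated), via mono‑olefination aldehyde 17 (not isolated)
Conditions: NaOMe (2.3 equiv), MeOH/CH2Cl2, 0 to 25 °C; then heptane, 80 °C
Reagents that add atoms: none
Why: Twofold Wittig olefination with the semi‑stabilised allylic ylide builds both new disubstituted double bonds, and heating converts the hindered Z isomers of these bonds to the all‑E polyene without touching the trisubstituted alkenes next to the alkynes.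

Step 11
Reactants: 12 ring B triflate, 18 C22 heptaene‑diyne (5 equiv, excess recovered)
Product: 19 tert‑butyldimethyl{[(1R)‑3,5,5‑trimethyl‑4‑[(3E,5E,7E,9E,11E,13E,15E)‑3,7,12,16‑tetramethyloctadeca‑3,5,7,9,11,13,15‑heptaene‑1,17‑diyn‑1‑yl]cyclohex‑3‑en‑1‑yl]oxy}silane
Conditions: Pd(PPh3)4 (5 mol%), CuI (10 mol%), Et3N, DMF, 25 °C, degassed, dark
Reagents that add atoms: none
Why: Sonogashira coupling of the enol triflate with one terminal alkyne of the diyne forms the C6'–C7' bond, and the large excess of diyne keeps the coupling on one end only.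

Step 12
Reactants: 19 ring B–C22 alkyne (2.2 equiv), 9 silicon‑tethered ring A bis‑triflate
Product: 20 diisopropylsilylene‑bridged pair of fully silylated target molecules (bridge between the two ring A O‑3 atoms, TBS on O‑4 and O‑3')
Conditions: Pd(PPh3)4 (10 mol%), CuI (20 mol%), Et3N, DMF, 40 °C, degassed, dark
Reagents that add atoms: none
Why: Twofold Sonogashira coupling (zerovalent palladium inserts into each enol triflate, the copper acetylide of 19 transmetalates) forms both C6–C7 bonds, and the rigid polyene cannot bridge the two triflates of one molecule, so each triflate takes its own chain.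

Step 13
Reactants: 20 bridged bis(silyl ether)
Product: 21 (3S,4S,3'R)‑4‑hydroxyalloxanthin (two molecules per molecule of 20)
Conditions: Bu4NF/AcOH 1:1 (8 equiv), THF, 0 to 25 °C, argon, dark; crystallisation
Reagents that add atoms: none
Why: Fluoride‑mediated desilylation cleaves the four TBS ethers and both Si–O bonds of the silylene under buffered conditions that spare the acid‑sensitive allylic diol, and no stereocentre or double bond is touched.

## Compound list

1 | ketoisophorone, 2,6,6‑trimethylcyclohex‑2‑ene‑1,4‑dione | CC1=CC(=O)CC(C)(C)C1=O | starting material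
2 | (S)‑phorenol, (4S)‑4‑hydroxy‑2,6,6‑trimethylcyclohex‑2‑en‑1‑one | CC1=C[C@@H](O)CC(C)(C)C1=O | intermediate
3 | (4S)‑4‑{[chloro(diisopropyl)silyl]oxy}‑2,6,6‑trimethylcyclohex‑2‑en‑1‑one | CC1=C[C@@H](O[Si](Cl)(C(C)C)C(C)C)CC(C)(C)C1=O | intermediate
4 | diisopropylbis{[(1S)‑3,5,5‑trimethyl‑4‑oxocyclohex‑2‑en‑1‑yl]oxy}silane | CC(C)[Si](C(C)C)(O[C@@H]1C=C(C)C(=O)C(C)(C)C1)O[C@@H]1C=C(C)C(=O)C(C)(C)C1 | intermediate
5 | diisopropylbis{[(1R,5S,6R)‑1,3,3‑trimethyl‑2‑oxo‑7‑oxabicyclo[4.1.0]heptan‑5‑yl]oxy}silane | CC(C)[Si](C(C)C)(O[C@H]1CC(C)(C)C(=O)[C@]2(C)O[C@H]12)O[C@H]1CC(C)(C)C(=O)[C@]2(C)O[C@H]12 | intermediate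
6 | diisopropylbis{[(1S,2S)‑2‑hydroxy‑3,5,5‑trimethyl‑4‑oxocyclohexyl]oxy}silane, epimers at C3 of each ring | CC(C)[Si](C(C)C)(O[C@H]1CC(C)(C)C(=O)C(C)[C@@H]1O)O[C@H]1CC(C)(C)C(=O)C(C)[C@@H]1O | intermediate
7 | diisopropylbis{[(1S,2S)‑2‑[(tert‑butyldimethylsilyl)oxy]‑3,5,5‑trimethyl‑4‑oxocyclohexyl]oxy}silane, epimers at C3 of each ring | CC(C)[Si](C(C)C)(O[C@H]1CC(C)(C)C(=O)C(C)[C@@H]1O[Si](C)(C)C(C)(C)C)O[C@H]1CC(C)(C)C(=O)C(C)[C@@H]1O[Si](C)(C)C(C)(C)C | intermediate
8 | dipotassium bis‑enolate of 7 | CC(C)[Si](C(C)C)(O[C@H]1CC(C)(C)C([O-])=C(C)[C@@H]1O[Si](C)(C)C(C)(C)C)O[C@H]1CC(C)(C)C([O-])=C(C)[C@@H]1O[Si](C)(C)C(C)(C)C.[K+].[K+] | intermediate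
9 | ring A bis‑triflate: diisopropylsilylene bridging O‑4 of two (3S,4S)‑3‑[(tert‑butyldimethylsilyl)oxy]‑2,6,6‑trimethylcyclohex‑1‑en‑1‑yl triflates | CC(C)[Si](C(C)C)(O[C@H]1CC(C)(C)C(OS(=O)(=O)C(F)(F)F)=C(C)[C@@H]1O[Si](C)(C)C(C)(C)C)O[C@H]1CC(C)(C)C(OS(=O)(=O)C(F)(F)F)=C(C)[C@@H]1O[Si](C)(C)C(C)(C)C | intermediate
10 | (4S)‑4‑[(tert‑butyldimethylsilyl)oxy]‑2,6,6‑trimethylcyclohex‑2‑en‑1‑one | CC1=C[C@@H](O[Si](C)(C)C(C)(C)C)CC(C)(C)C1=O | intermediate
11 | lithium (4R)‑4‑[(tert‑butyldimethylsilyl)oxy]‑2,6,6‑trimethylcyclohex‑1‑en‑1‑olate | CC1=C([O-])C(C)(C)C[C@H](O[Si](C)(C)C(C)(C)C)C1.[Li+] | intermediate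
12 | ring B triflate, (4R)‑4‑[(tert‑butyldimethylsilyl)oxy]‑2,6,6‑trimethylcyclohex‑1‑en‑1‑yl trifluoromethanesulfonate | CC1=C(OS(=O)(=O)C(F)(F)F)C(C)(C)C[C@H](O[Si](C)(C)C(C)(C)C)C1 | intermediate
13 | (E)‑3‑methylpent‑2‑en‑4‑yn‑1‑ol | C#C/C(C)=C/CO | starting material
14 | [(2E)‑3‑methylpent‑2‑en‑4‑yn‑1‑yl]triphenylphosphonium bromide | C#C/C(C)=C/C[P+](c1ccccc1)(c1ccccc1)c1ccccc1.[Br-] | intermediate
15 | (2E,4E,6E)‑2,7‑dimethylocta‑2,4,6‑trienedial | O=C/C(C)=C/C=C/C=C(\C)C=O | starting material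
16 | [(2E)‑3‑methylpent‑2‑en‑4‑yn‑1‑ylidene]triphenylphosphorane | C#C/C(C)=C/C=P(c1ccccc1)(c1ccccc1)c1ccccc1 | intermediate
17 | (2E,4E,6E,8E,10E)‑2,7,11‑trimethyltrideca‑2,4,6,8,10‑pentaen‑12‑ynal | C#C/C(C)=C/C=C/C(C)=C/C=C/C=C(\C)C=O | intermediate
18 | (3E,5E,7E,9E,11E,13E,15E)‑3,7,12,16‑tetramethyloctadeca‑3,5,7,9,11,13,15‑heptaene‑1,17‑diyne | C#C/C(C)=C/C=C/C(C)=C/C=C/C=C(C)/C=C/C=C(\C)C#C | intermediate
19 | ring B–C22 alkyne, (1R)‑silyl ether of the 3‑hydroxy‑7,8‑didehydro end group carrying the all‑E heptaene chain with a free terminal alkyne | C#C/C(C)=C/C=C/C(C)=C/C=C/C=C(C)/C=C/C=C(\C)C#CC1=C(C)C[C@@H](O[Si](C)(C)C(C)(C)C)CC1(C)C | intermediate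
20 | diisopropylsilylene‑bridged (through both ring A O‑3 atoms) pair of 4,3'‑bis‑O‑TBS‑(3S,4S,3'R)‑4‑hydroxyalloxanthin | CC(C)[Si](C(C)C)(O[C@H]1CC(C)(C)C(C#C/C(C)=C/C=C/C(C)=C/C=C/C=C(C)/C=C/C=C(\C)C#CC2=C(C)C[C@@H](O[Si](C)(C)C(C)(C)C)CC2(C)C)=C(C)[C@@H]1O[Si](C)(C)C(C)(C)C)O[C@H]1CC(C)(C)C(C#C/C(C)=C/C=C/C(C)=C/C=C/C=C(C)/C=C/C=C(\C)C#CC2=C(C)C[C@@H](O[Si](C)(C)C(C)(C)C)CC2(C)C)=C(C)[C@@H]1O[Si](C)(C)C(C)(C)C | intermediate
21 | (3S,4S,3'R)‑4‑hydroxyalloxanthin | CC1=C(C#C/C(C)=C/C=C/C(C)=C/C=C/C=C(C)/C=C/C=C(\C)C#CC2=C(C)[C@H](O)[C@@H](O)CC2(C)C)C(C)(C)C[C@H](O)C1 | target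

## Step count and risks

Total step count: 13. Longest linear sequence: 8 steps (steps 1, 2, 3, 4, 5, 6, 12, 13).

Steps most likely to fail:

Step 3 (twofold epoxidation). DBU may deprotonate the γ‑position of the silyloxy enone (loss of the C3 centre or isomerisation to the dione), and the anti selectivity must be high at both rings at once. The fallback sets out from 4 and comes back at 6 without an epoxide: copper‑catalysed conjugate borylation (B2pin2, CuCl, NaOt‑Bu, MeOH, THF) adds boron to each β‑carbon anti to the silyloxy group to give the bis(β‑boryl ketone) F1, and NaBO3·4H2O oxidation with retention gives 6.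

Step 6 (twofold enol triflation). The enolate carries a β‑silyloxy group and may eliminate to the enone instead of being triflated. The fallback sets out from 7 (with 19) and comes back at 20, avoiding the enolate and the triflate altogether: the lithium acetylide of 19 (LiN(SiMe3)2, then CeCl3, THF, −78 °C) adds to both ketones of 7 to give the bis(tertiary propargylic alcohol) F2, and dehydration with Burgess reagent (only the methyl‑bearing carbon has a β‑hydrogen) gives 20 directly.

Step 12 (twofold Sonogashira on the hindered bis‑triflate with a polyenyne). Copper‑mediated alkyne homocoupling and slow oxidative addition at the tetrasubstituted triflates can stop the reaction at the mono‑coupled stage. The fallback sets out from 19 and comes back at 20 by a copper‑free and amine‑free coupling: deprotonation of 19 (LiN(SiMe3)2) and quenching with Bu3SnCl gives the alkynylstannane F3, which undergoes Stille coupling with 9 (Pd(PPh3)4, LiCl, THF, 60 °C) to give 20.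

## Further compounds

F1 | step 3 | diisopropylbis{[(1S,2S)‑3,5,5‑trimethyl‑4‑oxo‑2‑(4,4,5,5‑tetramethyl‑1,3,2‑dioxaborolan‑2‑yl)cyclohexyl]oxy}silane (boron anti to the silyloxy group) | CC(C)[Si](C(C)C)(O[C@H]1CC(C)(C)C(=O)C(C)[C@@H]1B2OC(C)(C)C(C)(C)O2)O[C@H]1CC(C)(C)C(=O)C(C)[C@@H]1B2OC(C)(C)C(C)(C)O2
F2 | step 6 | silylene‑bridged bis(tertiary propargylic alcohol) from addition of the acetylide of 19 to both ketones of 7 | CC(C)[Si](C(C)C)(O[C@H]1CC(C)(C)C(O)(C#C/C(C)=C/C=C/C(C)=C/C=C/C=C(C)/C=C/C=C(\C)C#CC2=C(C)C[C@@H](O[Si](C)(C)C(C)(C)C)CC2(C)C)C(C)[C@@H]1O[Si](C)(C)C(C)(C)C)O[C@H]1CC(C)(C)C(O)(C#C/C(C)=C/C=C/C(C)=C/C=C/C=C(C)/C=C/C=C(\C)C#CC2=C(C)C[C@@H](O[Si](C)(C)C(C)(C)C)CC2(C)C)C(C)[C@@H]1O[Si](C)(C)C(C)(C)C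
F3 | step 12 | tributylstannyl alkyne of 19 | CCCC[Sn](CCCC)(CCCC)C#C/C(C)=C/C=C/C(C)=C/C=C/C=C(C)/C=C/C=C(\C)C#CC1=C(C)C[C@@H](O[Si](C)(C)C(C)(C)C)CC1(C)C
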